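The constants used here were drawn at random within sensible limits; no experiment stands behind them.

5 questions stand here: the order of the 4 set-ups, and the amount of intermediate in each.

| setting | alder | oak | birch | larch |
|---|---|---|---|---|
| substrate | 0.20 M | 0.20 M | 0.20 M | 0.20 M (fed, over 2.00 h) |
| partner | 0.200 M | 0.200 M | 0.200 M | 0.200 M |
| free catalyst | 2.4 mM | 2.4 mM | 2.4 mM | 2.4 mM |
| second catalyst | 2.0 mM | 2.0 mM | 2.0 mM | 2.0 mM |
| time | 2.5 h |  |  | 2.5 h |
| remark | everything together in a closed stirred flask, run for 2.5 h | one stirred flow tank at steady state, fed with the mixture as stated, mean residence time 12.5 h | a single well-mixed tank run continuously and read at steady state, 2.5 h in it on average | a stirred flask in which substrate is dosed at a steady rate over 2.00 h without added volume, worked up at 2.5 h |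

    free catalyst → spent catalyst (k1 = 4.29 × 10⁻⁵ s⁻¹)
    substrate + target → side product (k2 = 6.95 × 10⁻⁴ M⁻¹ s⁻¹)
    substrate + free catalyst ⇌ free catalyst + intermediate (K3 = 1.9, k3 = 0.0522 M⁻¹ s⁻¹)
    partner + second catalyst + intermediate → second catalyst + target (k4 = 0.339 M⁻² s⁻¹)

1. order of the set-ups by the amount of intermediate at the outlet or at the end, in percent of the substrate put in, highest first (alder / oak / birch / larch)
2. amount of intermediate at the outlet or at the end, in percent of the substrate put in, alder
3. amount of intermediate at the outlet or at the end, in percent of the substrate put in, oak
4. amount of intermediate at the outlet or at the end, in percent of the substrate put in, birch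
5. amount of intermediate at the outlet or at the end, in percent of the substrate put in, larch

- a species is counted by the substrate in it: one side product counts as two
- the stated concentrations are those of everything mixed, before any reaction; amounts are the same in each set-up
- the feed brings no volume worth counting
- run time (alder): 2.5 h

You carry one quantity, Q: the pseudo-first-order rate at which free catalyst makes intermediate from substrate, divided by the rate at which partner and second catalyst drain intermediate to target. As charged, Q is 0.924. My ledger follows substrate through birch.

1. Substrate is the limiting reagent: 0.20 M meets 0.200 M of partner, but one side product takes two substrate and one partner.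

2. Birch keeps 72.1% of its free catalyst, so Q there is 0.667. Oak, with 12.5 h, has Q at 0.315, lower than birch's.

3. In one birch residence time, against a washout of 1, the drain counts 1.22 and the way back to substrate 0.428. Intermediate per substrate is therefore Q times drain over the sum of these three: 0.307.

4. Without side product, the books read 59.5% substrate, 18.3% intermediate and 22.3% passed on.

5. Target meets substrate in the tank, giving 0.744 side product per target left. So 42.7% of what passed on takes a second substrate, an entry of 9.51%.

6. Sharing the rest in the same proportions closes the books: 53.8% substrate, 16.5% intermediate, 20.2% passed on, plus that second-substrate entry. I held partner at its charge, though the passed-on entry uses some, so I expect birch somewhat higher.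

The forecast gives alder > larch > birch > oak: alder 27.5%, oak 9.6%, birch 18.6%, larch 23.2%. Its birch is higher than my 16.5%. For oak it argues that the long stay "lets the catalyst decay and the intermediate drain into target and side product".

The simulation gives alder > larch > birch > oak: alder 27.9%, oak 9.64%, birch 18.6%, larch 23.3%, the forecast's order, with every amount within its margin.

In birch, with partner standing at 0.163 M, the make runs at 0.325 h⁻¹ against a drain of 0.398 h⁻¹, slower than the drain, so Q is 0.818 and intermediate reads 18.6%. Alder left ten times as long has, by first-order decay, 2.10% of its free catalyst, so Q with partner taken as charged is 0.0194, and intermediate reads 0.753% after 25.0 h.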